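**Retrosynthetic overview**

1. Gardenin D ⇐ hydrogenolysis of a 3'-O-benzyl ether and exchange of C5–Br for C5–OH ⇐ 3'-O-benzyl-5-bromo-6,7,8,4'-tetramethoxyflavone.
2. Ring C ⇐ O1–C8a bond: copper-catalysed intramolecular O-arylation of the enolate of 1-(2,6-dibromo-3,4,5-trimethoxyphenyl)-3-(3-benzyloxy-4-methoxyphenyl)propane-1,3-dione.
3. Feature used: in ring A both carbons next to C4a carry oxygen (C8a bears O1 of ring C, C5 bears the free hydroxyl) and C6, C7 and C8 carry methoxy groups, so a 2,6-dibromo-3,4,5-trimethoxyphenyl ketone, symmetric about the C4a–C7 axis, supplies both positions without any regiochemical choice.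
4. Diketone ⇐ C3–C4 bond: Claisen acylation of the lithium enolate of 3-benzyloxy-4-methoxyacetophenone with 2,6-dibromo-3,4,5-trimethoxybenzoyl chloride, itself from 3,4,5-trimethoxybenzoic acid by double bromination.
5. Ring order: rings A and B are bought; ring C is the only ring formed (step 5).

Key step: step 5

Remark on the chemistry: diketone 9 is expected to exist mainly as its enol tautomer; it is named and drawn in the diketo form.

**Route**

Step 1
Reactants: 1 3,4,5-trimethoxybenzoic acid
Product: 2 2,6-dibromo-3,4,5-trimethoxybenzoic acid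
Conditions: Br2 (2.5 equiv), AcOH, 25 → 60 °C; aq. Na2S2O3
Reagents that add atoms: bromine, BrBr
Why: Electrophilic aromatic bromination, in which C2 and C6 are each ortho to one methoxy group and para to another, the acidic medium keeps the carboxyl group protonated so that ipso bromodecarboxylation at C1 is disfavoured, and the symmetry of the acid allows only one dibromide.

Step 2
Reactants: 2 2,6-dibromo-3,4,5-trimethoxybenzoic acid
Product: 3 2,6-dibromo-3,4,5-trimethoxybenzoyl chloride
Conditions: (COCl)2 (1.5 equiv), DMF (cat.), CH2Cl2, 0 → 25 °C; evaporate, use crude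
Reagents that add atoms: oxalyl chloride, O=C(Cl)C(=O)Cl
Why: Acid chloride formation through the Vilsmeier-type chloroiminium activator, which should convert even 2,6-disubstituted benzoic acids while aryl bromides and methyl ethers stay untouched.

Step 3
Reactants: 4 3-hydroxy-4-methoxyacetophenone; 5 benzyl bromide
Product: 6 3-benzyloxy-4-methoxyacetophenone
Conditions: K2CO3 (1.5 equiv), DMF, 60 °C
Reagents that add atoms: benzyl bromide (compound 5), BrCc1ccccc1
Why: Williamson ether synthesis on the phenoxide, under which the methyl ketone is not alkylated by the weak carbonate base.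

Step 4
Reactants: 6 3-benzyloxy-4-methoxyacetophenone; 3 2,6-dibromo-3,4,5-trimethoxybenzoyl chloride
Product: 9 1-(2,6-dibromo-3,4,5-trimethoxyphenyl)-3-(3-benzyloxy-4-methoxyphenyl)propane-1,3-dione, via lithium 1-(3-benzyloxy-4-methoxyphenyl)ethenolate 7 (not isolated), via lithium salt of the diketone 8 (not isolated)
Conditions: 6 (1.0 equiv), LiN(SiMe3)2 (2.1 equiv), THF, −78 °C; then 3 (1.0 equiv) in THF, −78 → 0 °C; 1 M HCl
Reagents that add atoms: none
Why: Crossed Claisen C-acylation of a preformed lithium enolate by an acid chloride, in which the second equivalent of base turns the diketone into its chelated lithium salt 8 as it forms and so prevents proton exchange and double acylation, while the silylamide at −78 °C should cause no bromine–lithium exchange.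

Step 5
Reactants: 9 1-(2,6-dibromo-3,4,5-trimethoxyphenyl)-3-(3-benzyloxy-4-methoxyphenyl)propane-1,3-dione
Product: 10 2-(3-benzyloxy-4-methoxyphenyl)-5-bromo-6,7,8-trimethoxy-4H-chromen-4-one (3'-O-benzyl-5-bromo-6,7,8,4'-tetramethoxyflavone)
Conditions: CuI (10 mol%), 1,10-phenanthroline (20 mol%), K3PO4 (2 equiv), DMF (0.05 M), 100 °C, N2
Reagents that add atoms: none
Why: K3PO4 deprotonates the diketone, and the enolate, in the rotamer that turns its ring B side oxygen toward ring A, binds monovalent copper; the neighbouring C–Br bond then adds oxidatively to give an aryl copper enolate at trivalent copper, and C–O reductive elimination forms the O1–C8a bond and returns CuI to the cycle. The closest known reaction type is the copper-catalysed intramolecular Ullmann O-arylation of 1-(2-haloaryl)-1,3-diketones to chromones and flavones, where the diketonate can also act as a ligand on copper. Ring C closes as a six-membered ring with the C–Br bond outside it (6-exo attack of oxygen on the aryl carbon, through a seven-membered cupracycle), whereas closure through the central carbon or through the ring A side oxygen would give a four-membered ring and is excluded. No stereocentre is formed. The step needs a choice between two bromides and a single closure: the two bromides are exchanged by rotation about the aryl–carbonyl bond of the symmetric 2,6-dibromo-3,4,5-trimethoxyphenyl group, so either closure gives the same flavone, and only one enolate oxygen can reach the ring, so the second bromide survives and ends at C5, peri to the C4 carbonyl. Dry, degassed and fairly dilute conditions should hold back retro-Claisen cleavage, intermolecular C-arylation and reductive loss of the remaining bromide.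

Step 6
Reactants: 10 2-(3-benzyloxy-4-methoxyphenyl)-5-bromo-6,7,8-trimethoxy-4H-chromen-4-one
Product: 11 2-(3-benzyloxy-4-methoxyphenyl)-5-hydroxy-6,7,8-trimethoxy-4H-chromen-4-one (3'-O-benzylgardenin D)
Conditions: CuI (10 mol%), 1,10-phenanthroline (20 mol%), CsOH·H2O (3 equiv), DMSO/H2O (1:1), 100 °C; then 1 M HCl
Reagents that add atoms: cesium hydroxide, [Cs+].[OH-]
Why: Ullmann-type copper-catalysed hydroxylation of an aryl bromide, in which the peri C4 carbonyl activates the C5–Br bond and can guide copper to it, the phenoxide formed resists further attack, and any ring C opened by hydroxide should close again on acidic work-up.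

Step 7
Reactants: 11 2-(3-benzyloxy-4-methoxyphenyl)-5-hydroxy-6,7,8-trimethoxy-4H-chromen-4-one
Product: 12 gardenin D (5,3'-dihydroxy-6,7,8,4'-tetramethoxyflavone)
Conditions: H2 (1 atm), 10% Pd/C, EtOAc/MeOH (1:1), 25 °C
Reagents that add atoms: none
Why: Hydrogenolysis of the benzyl aryl ether over palladium on carbon, placed after the bromide has been replaced so that no C–Br bond is exposed to hydrogen, under mild conditions that should leave the flavone C2=C3 bond and the methyl ethers intact.

**Compound list**

1 | 3,4,5-trimethoxybenzoic acid | COc1cc(C(=O)O)cc(OC)c1OC | starting material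
2 | 2,6-dibromo-3,4,5-trimethoxybenzoic acid | COc1c(OC)c(Br)c(C(=O)O)c(Br)c1OC | intermediate
3 | 2,6-dibromo-3,4,5-trimethoxybenzoyl chloride | COc1c(OC)c(Br)c(C(Cl)=O)c(Br)c1OC | intermediate
4 | 3-hydroxy-4-methoxyacetophenone | CC(=O)c1ccc(OC)c(O)c1 | starting material
5 | benzyl bromide | BrCc1ccccc1 | starting material
6 | 3-benzyloxy-4-methoxyacetophenone | CC(=O)c1ccc(OC)c(OCc2ccccc2)c1 | intermediate
7 | lithium 1-(3-benzyloxy-4-methoxyphenyl)ethenolate (lithium enolate of 6, not isolated) | [Li+].[O-]C(=C)c1ccc(OC)c(OCc2ccccc2)c1 | intermediate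
8 | lithium salt (chelated Z-enolate) of diketone 9, not isolated | [Li+].COc1ccc(/C([O-])=C/C(=O)c2c(Br)c(OC)c(OC)c(OC)c2Br)cc1OCc1ccccc1 | intermediate
9 | 1-(2,6-dibromo-3,4,5-trimethoxyphenyl)-3-(3-benzyloxy-4-methoxyphenyl)propane-1,3-dione | COc1ccc(C(=O)CC(=O)c2c(Br)c(OC)c(OC)c(OC)c2Br)cc1OCc1ccccc1 | intermediate
10 | 2-(3-benzyloxy-4-methoxyphenyl)-5-bromo-6,7,8-trimethoxy-4H-chromen-4-one | COc1ccc(-c2cc(=O)c3c(Br)c(OC)c(OC)c(OC)c3o2)cc1OCc1ccccc1 | intermediate
11 | 2-(3-benzyloxy-4-methoxyphenyl)-5-hydroxy-6,7,8-trimethoxy-4H-chromen-4-one | COc1ccc(-c2cc(=O)c3c(O)c(OC)c(OC)c(OC)c3o2)cc1OCc1ccccc1 | intermediate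
12 | gardenin D | COc1ccc(-c2cc(=O)c3c(O)c(OC)c(OC)c(OC)c3o2)cc1O | target

**Step count**

Total steps: 7. Longest linear sequence: 6 (steps 1, 2, 4, 5, 6, 7, from compound 1).

**Steps most likely to fail**

Step 6. The bromide sits between C4a and the C6 methoxy group, so substitution may be slow, and hot hydroxide may instead open ring C with retro-Claisen cleavage or the bromine may be lost reductively. The fallback sets out from 10 and comes back at 12, replacing hydroxide by methoxide and using the C4 carbonyl to free the C5 oxygen. Copper-catalysed methoxylation (CuBr cat., NaOMe, MeOH/DMF, 100 °C) should give 3'-benzyloxy-5,6,7,8,4'-pentamethoxyflavone F1. Treatment of F1 with BCl3 and pentamethylbenzene in CH2Cl2 (−78 → 0 °C) should then cleave the 5-methyl ether selectively, through boron chelated between O5 and the C4 carbonyl, and remove the benzyl group in the same operation, so that step 7 is not needed.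

Step 5. The diketonate may hold copper in a stable O,O-chelate whose geometry keeps the ring B side oxygen away from the C–Br bond; oxidative addition is then slow and reductive debromination or retro-Claisen cleavage takes over. The fallback sets out from 2 and comes back at 10, reversing the order of the two C–O bond formations on ring A. One bromide of 2 is replaced by hydroxide under carboxylate-assisted copper catalysis (CuSO4 cat., aq. NaOH, pyridine, reflux; the phenoxide formed deactivates the second bromide) to give 6-bromo-2-hydroxy-3,4,5-trimethoxybenzoic acid F2. Acetone with trifluoroacetic anhydride and trifluoroacetic acid converts it into the acetonide 5-bromo-6,7,8-trimethoxy-2,2-dimethyl-4H-1,3-benzodioxin-4-one F3. Enolate 7 (2 equiv, THF, −78 → 0 °C) opens F3 with loss of acetone to 1-(6-bromo-2-hydroxy-3,4,5-trimethoxyphenyl)-3-(3-benzyloxy-4-methoxyphenyl)propane-1,3-dione F4. Acid (p-TsOH cat., toluene, 80 °C) cyclodehydrates F4 to 10, ring C now closing by attack of the phenol on the ring B side carbonyl.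

Step 4. Attack on the doubly ortho-substituted acyl carbon may be slow, so that O-acylation of the enolate or consumption of the acid chloride by the amide base competes with C-acylation. The fallback sets out from 3 and comes back at 9, making the C3–C4 bond by an aldol addition, which can only take place at carbon. Reduction of 3 with LiAlH(OtBu)3 (THF, −78 °C) should give 2,6-dibromo-3,4,5-trimethoxybenzaldehyde F5. Addition of enolate 7 (THF, −78 °C, cold quench to avoid dehydration) gives racemic 1-(3-benzyloxy-4-methoxyphenyl)-3-(2,6-dibromo-3,4,5-trimethoxyphenyl)-3-hydroxypropan-1-one F6. Oxidation of F6 with IBX (EtOAc, 75 °C) gives 9.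

**Further compounds**

F1 | step 6 | 3'-benzyloxy-5,6,7,8,4'-pentamethoxyflavone | COc1ccc(-c2cc(=O)c3c(OC)c(OC)c(OC)c(OC)c3o2)cc1OCc1ccccc1
F2 | step 5 | 6-bromo-2-hydroxy-3,4,5-trimethoxybenzoic acid | OC(=O)c1c(O)c(OC)c(OC)c(OC)c1Br
F3 | step 5 | 5-bromo-6,7,8-trimethoxy-2,2-dimethyl-4H-1,3-benzodioxin-4-one | CC1(C)OC(=O)c2c(Br)c(OC)c(OC)c(OC)c2O1
F4 | step 5 | 1-(6-bromo-2-hydroxy-3,4,5-trimethoxyphenyl)-3-(3-benzyloxy-4-methoxyphenyl)propane-1,3-dione | COc1ccc(C(=O)CC(=O)c2c(O)c(OC)c(OC)c(OC)c2Br)cc1OCc1ccccc1
F5 | step 4 | 2,6-dibromo-3,4,5-trimethoxybenzaldehyde | COc1c(OC)c(Br)c(C=O)c(Br)c1OC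
F6 | step 4 | racemic 1-(3-benzyloxy-4-methoxyphenyl)-3-(2,6-dibromo-3,4,5-trimethoxyphenyl)-3-hydroxypropan-1-one | COc1ccc(C(=O)CC(O)c2c(Br)c(OC)c(OC)c(OC)c2Br)cc1OCc1ccccc1
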